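**Retrosynthetic overview**
1. Target 22 ⇐ hydrogenolysis of five arylmethyl ethers in the fully protected cis-flavan-3-yl ester 21.
2. 21 (ring C, C2 and C3, ester on O3) ⇐ ring expansion of the 2-(α-acyloxybenzyl)-2,3-dihydrobenzofuran 19: the ring oxygen moves to the benzylic carbon and the carboxylate moves to the former furan C2.
3. 19 ⇐ esterification of threo carbinol 13 with acid 18 (catechol, MeI, CO2); 13 ⇐ phenoxide displacement of chloride in anti-chlorohydrin 12.
4. 12 ⇐ aryl Grignard 11 (from catechol) + (3R)-3-chlorochroman-2-ol 7 ⇐ enamine chlorination of lactol 6 ⇐ phenol 4 (resorcinol, C–H borylation/oxidation) + acrolein.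
5. Ring order: ring A (resorcinol) → transient lactol ring → dihydrofuran ring → ring C by expansion; ring B and the vanilloyl ring are carried in from catechol.

Assumption: arylmethyl halides, MeI and CO2 are treated as reagents; the starting materials are resorcinol, acrolein and catechol.

**Route**

Step 1
Reactants: 1 resorcinol
Product: 2 1,3-bis[(4-methylbenzyl)oxy]benzene
Conditions: 4-MeC6H4CH2Cl (2.2 equiv), K2CO3, KI (cat.), DMF, 60 °C
Reagents that add atoms: 4-methylbenzyl chloride, Cc1ccc(CCl)cc1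
Why: Double Williamson etherification; the para-substituted benzyl rings have every C–H ortho to a substituent, so they stay inert in the borylation of step 2.

Step 2
Reactants: 2 1,3-bis[(4-methylbenzyl)oxy]benzene
Product: 4 3,5-bis[(4-methylbenzyl)oxy]phenol, via pinacol arylboronate 3 (not isolated)
Conditions: [Ir(OMe)(cod)]2 (1.5 mol%), dtbpy (3 mol%), B2pin2 (0.6 equiv), THF, 80 °C; then KHSO5 (as 2KHSO5·KHSO4·K2SO4), acetone/H2O, 0 °C → rt
Reagents that add atoms: potassium peroxymonosulfate, [K+].[O-]S(=O)(=O)OO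
Why: Sterically controlled Ir-catalysed C–H borylation goes to C5, the only C–H flanked by two hydrogens, and in-pot oxidation of the C–B bond gives the phenol (one-pot borylation/oxidation).

Step 3
Reactants: 4 3,5-bis[(4-methylbenzyl)oxy]phenol; 5 acrolein
Product: 6 5,7-bis[(4-methylbenzyl)oxy]-3,4-dihydro-2H-chromen-2-ol (lactol, racemic at C2)
Conditions: acrolein (1.1 equiv, slow addition), pyrrolidine/PhCO2H (20 mol%), CH2Cl2, 0 °C → rt
Reagents that add atoms: none
Why: Iminium-catalysed Friedel–Crafts conjugate addition of the ortho carbon of the phloroglucinol-type phenol to acrolein, then hemiacetalisation, gives the 2-hydroxychroman with O1, O5 and O7 in place.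

Step 4
Reactants: 6 5,7-bis[(4-methylbenzyl)oxy]-3,4-dihydro-2H-chromen-2-ol
Product: 7 (3R)-3-chloro-5,7-bis[(4-methylbenzyl)oxy]-3,4-dihydro-2H-chromen-2-ol (anomer mixture)
Conditions: 2,5-diphenylpyrrolidine (10 mol%, the C2-symmetric antipode that gives the 3R chloride), NCS (1.05 equiv), CH2Cl2, −20 °C
Reagents that add atoms: N-chlorosuccinimide, O=C1CCC(=O)N1Cl
Why: Enamine-catalysed asymmetric α-chlorination of the open aldehyde form; the amine shields one enamine face and sets C3 as R, and low temperature with near-stoichiometric NCS spares the electron-rich ring A.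

Step 5
Reactants: 8 catechol
Product: 9 1,2-bis(benzyloxy)benzene
Conditions: BnBr (2.2 equiv), K2CO3, DMF, rt
Reagents that add atoms: benzyl bromide, BrCc1ccccc1
Why: Williamson etherification of both phenols.

Step 6
Reactants: 9 1,2-bis(benzyloxy)benzene
Product: 10 4-bromo-1,2-bis(benzyloxy)benzene
Conditions: NBS (1.0 equiv), MeCN, 0 °C → rt
Reagents that add atoms: N-bromosuccinimide, O=C1CCC(=O)N1Br
Why: Electrophilic aromatic bromination para to an alkoxy group, the only unhindered activated position.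

Step 7
Reactants: 7 (3R)-3-chloro-5,7-bis[(4-methylbenzyl)oxy]-3,4-dihydro-2H-chromen-2-ol; 10 4-bromo-1,2-bis(benzyloxy)benzene
Product: 12 (1S,2R)-1-[3,4-bis(benzyloxy)phenyl]-2-chloro-3-{2-hydroxy-4,6-bis[(4-methylbenzyl)oxy]phenyl}propan-1-ol (anti-chlorohydrin), via arylmagnesium bromide 11 (not isolated)
Conditions: 10, Mg, LiCl, THF, 40 °C (2.3 equiv of 11); then 7, THF, −78 → −40 °C; then H2O
Reagents that add atoms: none
Why: The first equivalent of Grignard reagent opens the lactol to the magnesium phenoxide of the (R)-α-chloro aldehyde and the second adds anti to the C–Cl dipole (Cornforth–Evans model, 1,2-anti chlorohydrin), setting the carbinol carbon as S.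

Step 8
Reactants: 12 anti-chlorohydrin
Product: 13 (S)-[3,4-bis(benzyloxy)phenyl]{(2S)-4,6-bis[(4-methylbenzyl)oxy]-2,3-dihydro-1-benzofuran-2-yl}methanol (threo)
Conditions: K2CO3 (1.5 equiv), MeCN, 40 °C
Reagents that add atoms: none
Why: Carbonate in an aprotic solvent deprotonates only the phenol, whose 5-exo-tet SN2 attack on C–Cl (intramolecular Williamson) inverts that carbon to 2S and leaves the carbinol carbon untouched.

Step 9
Reactants: 8 catechol
Product: 14 2-methoxyphenol
Conditions: MeI (0.5 equiv relative to catechol), K2CO3, acetone, reflux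
Reagents that add atoms: iodomethane, CI
Why: Mono-O-methylation (Williamson) with catechol in excess to suppress the dimethyl ether.

Step 10
Reactants: 14 2-methoxyphenol
Product: 15 4-bromo-2-methoxyphenol
Conditions: NBS (1.0 equiv), MeCN, −20 → 0 °C
Reagents that add atoms: N-bromosuccinimide, O=C1CCC(=O)N1Br
Why: Electrophilic bromination para to the free OH, the stronger director.

Step 11
Reactants: 15 4-bromo-2-methoxyphenol
Product: 16 1-(benzyloxy)-4-bromo-2-methoxybenzene
Conditions: BnBr (1.1 equiv), K2CO3, DMF, rt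
Reagents that add atoms: benzyl bromide, BrCc1ccccc1
Why: Williamson etherification; benzyl masks the phenol until the final hydrogenolysis.

Step 12
Reactants: 16 1-(benzyloxy)-4-bromo-2-methoxybenzene
Product: 18 4-(benzyloxy)-3-methoxybenzoic acid, via aryllithium 17 (not isolated)
Conditions: n-BuLi (1.05 equiv), THF, −78 °C; CO2; then aq HCl
Reagents that add atoms: carbon dioxide, O=C=O
Why: Bromine–lithium exchange followed by carboxylation of the aryllithium.

Step 13
Reactants: 13 threo carbinol; 18 4-(benzyloxy)-3-methoxybenzoic acid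
Product: 19 (S)-[3,4-bis(benzyloxy)phenyl]{(2S)-4,6-bis[(4-methylbenzyl)oxy]-2,3-dihydro-1-benzofuran-2-yl}methyl 4-(benzyloxy)-3-methoxybenzoate
Conditions: DCC (1.3 equiv), DMAP (0.2 equiv), CH2Cl2, 0 °C → rt
Reagents that add atoms: none
Why: Steglich esterification acylates the carbinol oxygen, so both stereocentres are retained and the acyl group sits where the ring expansion needs it.

Step 14
Reactants: 19 threo benzylic ester
Product: 21 (2R,3R)-2-[3,4-bis(benzyloxy)phenyl]-5,7-bis[(4-methylbenzyl)oxy]-3,4-dihydro-2H-chromen-3-yl 4-(benzyloxy)-3-methoxybenzoate, via oxiranium carboxylate ion pair 20 (not isolated)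
Conditions: Sc(OTf)3 (5 mol%), CH2Cl2 (0.01 M), −40 → 0 °C
Reagents that add atoms: none
Why: Proposed new method: Sc(OTf)3 ionises the electron-rich benzylic carboxylate to a contact ion pair while the antiperiplanar furan oxygen bridges to the benzylic carbon with inversion (cis-fused oxiranium 20), and the carboxylate, held on the opposite face, closes on the former furan C2 with inversion, so the five-membered ring grows to ring C, the (αS,2S) centres become 2R and 3R (cis) and the ester arrives on O3, the chroman 3-ester being the non-ionisable sink; the closest known reactions are the zinc-acetate-mediated expansion of 2-(1-sulfonyloxyalkyl)tetrahydrofurans to 3-acetoxytetrahydropyrans through bicyclic epoxonium ions and the aziridinium ring expansion of prolinols, neither shown for an aryl ether oxygen, a carboxylate that is both leaving group and nucleophile, or a flavan.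

Step 15
Reactants: 21 protected cis-flavan-3-yl ester
Product: 22 (2R,3R)-2-(3,4-dihydroxyphenyl)-5,7-dihydroxy-3,4-dihydro-2H-chromen-3-yl 4-hydroxy-3-methoxybenzoate (target)
Conditions: H2 (1 atm), Pd(OH)2/C, THF/MeOH, rt
Reagents that add atoms: none
Why: Hydrogenolysis of all five arylmethyl ethers under neutral conditions leaves the flavan C2–O1 bond, the ester and both stereocentres untouched (standard end-game for catechin esters).

**Compound list**
1 | resorcinol | Oc1cccc(O)c1 | starting material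
2 | 1,3-bis[(4-methylbenzyl)oxy]benzene | Cc1ccc(COc2cccc(OCc3ccc(C)cc3)c2)cc1 | intermediate
3 | 2-{3,5-bis[(4-methylbenzyl)oxy]phenyl}-4,4,5,5-tetramethyl-1,3,2-dioxaborolane | Cc1ccc(COc2cc(OCc3ccc(C)cc3)cc(B3OC(C)(C)C(C)(C)O3)c2)cc1 | intermediate
4 | 3,5-bis[(4-methylbenzyl)oxy]phenol | Cc1ccc(COc2cc(O)cc(OCc3ccc(C)cc3)c2)cc1 | intermediate
5 | acrolein | C=CC=O | starting material
6 | 5,7-bis[(4-methylbenzyl)oxy]-3,4-dihydro-2H-chromen-2-ol | OC1CCc2c(OCc3ccc(C)cc3)cc(OCc3ccc(C)cc3)cc2O1 | intermediate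
7 | (3R)-3-chloro-5,7-bis[(4-methylbenzyl)oxy]-3,4-dihydro-2H-chromen-2-ol | OC1[C@H](Cl)Cc2c(OCc3ccc(C)cc3)cc(OCc3ccc(C)cc3)cc2O1 | intermediate
8 | catechol | Oc1ccccc1O | starting material
9 | 1,2-bis(benzyloxy)benzene | c1ccc(COc2ccccc2OCc2ccccc2)cc1 | intermediate
10 | 4-bromo-1,2-bis(benzyloxy)benzene | Brc1ccc(OCc2ccccc2)c(OCc2ccccc2)c1 | intermediate
11 | [3,4-bis(benzyloxy)phenyl]magnesium bromide | Br[Mg]c1ccc(OCc2ccccc2)c(OCc2ccccc2)c1 | intermediate
12 | (1S,2R)-1-[3,4-bis(benzyloxy)phenyl]-2-chloro-3-{2-hydroxy-4,6-bis[(4-methylbenzyl)oxy]phenyl}propan-1-ol | O[C@@H](c1ccc(OCc2ccccc2)c(OCc2ccccc2)c1)[C@H](Cl)Cc1c(O)cc(OCc2ccc(C)cc2)cc1OCc1ccc(C)cc1 | intermediate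
13 | (S)-[3,4-bis(benzyloxy)phenyl]{(2S)-4,6-bis[(4-methylbenzyl)oxy]-2,3-dihydro-1-benzofuran-2-yl}methanol | O[C@@H](c1ccc(OCc2ccccc2)c(OCc2ccccc2)c1)[C@@H]1Cc2c(OCc3ccc(C)cc3)cc(OCc3ccc(C)cc3)cc2O1 | intermediate
14 | 2-methoxyphenol | COc1ccccc1O | intermediate
15 | 4-bromo-2-methoxyphenol | COc1cc(Br)ccc1O | intermediate
16 | 1-(benzyloxy)-4-bromo-2-methoxybenzene | COc1cc(Br)ccc1OCc1ccccc1 | intermediate
17 | [4-(benzyloxy)-3-methoxyphenyl]lithium | [Li]c1ccc(OCc2ccccc2)c(OC)c1 | intermediate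
18 | 4-(benzyloxy)-3-methoxybenzoic acid | COc1cc(C(=O)O)ccc1OCc1ccccc1 | intermediate
19 | (S)-[3,4-bis(benzyloxy)phenyl]{(2S)-4,6-bis[(4-methylbenzyl)oxy]-2,3-dihydro-1-benzofuran-2-yl}methyl 4-(benzyloxy)-3-methoxybenzoate | COc1cc(C(=O)O[C@@H](c2ccc(OCc3ccccc3)c(OCc3ccccc3)c2)[C@@H]2Cc3c(OCc4ccc(C)cc4)cc(OCc4ccc(C)cc4)cc3O2)ccc1OCc1ccccc1 | intermediate
20 | cis-fused aryloxiranium cation paired with 4-(benzyloxy)-3-methoxybenzoate (scandium-bound) | [C@@H]1(c4ccc(OCc5ccccc5)c(OCc5ccccc5)c4)[C@@H]2Cc3c(OCc6ccc(C)cc6)cc(OCc6ccc(C)cc6)cc3[O+]12.COc1cc(C(=O)[O-])ccc1OCc1ccccc1 | intermediate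
21 | (2R,3R)-2-[3,4-bis(benzyloxy)phenyl]-5,7-bis[(4-methylbenzyl)oxy]-3,4-dihydro-2H-chromen-3-yl 4-(benzyloxy)-3-methoxybenzoate | COc1cc(C(=O)O[C@@H]2Cc3c(OCc4ccc(C)cc4)cc(OCc4ccc(C)cc4)cc3O[C@@H]2c2ccc(OCc3ccccc3)c(OCc3ccccc3)c2)ccc1OCc1ccccc1 | intermediate
22 | (2R,3R)-2-(3,4-dihydroxyphenyl)-5,7-dihydroxy-3,4-dihydro-2H-chromen-3-yl 4-hydroxy-3-methoxybenzoate | COc1cc(C(=O)O[C@@H]2Cc3c(O)cc(O)cc3O[C@@H]2c2ccc(O)c(O)c2)ccc1O | target

**Step count and risks**
Total steps: 15. Longest linear sequence: 9 (steps 1, 2, 3, 4, 7, 8, 13, 14, 15).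

Most likely to fail:

Step 14 (the new ring expansion). The benzylic cation is strongly stabilised by ring B, so the ion pair may dissociate before the carboxylate closes on the furan carbon. That would give the 2,3-trans ester, E1 loss to a 2-benzylbenzofuran, or Friedel–Crafts attack on ring A of a second molecule. Dilution, low temperature and a non-polar solvent are chosen to keep the ion pair tight. The cis product is recognised by a small J(H2,H3). Fallback with known chemistry, setting out from chlorohydrin 12: NaH (2.1 equiv), THF, −20 °C closes the alkoxide onto C–Cl to give 2-{[(2S,3S)-3-[3,4-bis(benzyloxy)phenyl]oxiran-2-yl]methyl}-3,5-bis[(4-methylbenzyl)oxy]phenol F1. Catalytic camphorsulfonic acid in CH2Cl2 at 0 °C brings the phenol in 6-endo at the benzylic carbon to give (2R,3S)-2-[3,4-bis(benzyloxy)phenyl]-5,7-bis[(4-methylbenzyl)oxy]-3,4-dihydro-2H-chromen-3-ol F2. Dess–Martin periodinane gives (2R)-2-[3,4-bis(benzyloxy)phenyl]-5,7-bis[(4-methylbenzyl)oxy]-2H-chromen-3(4H)-one F3. LiBH(s-Bu)3, THF, −78 °C delivers hydride trans to the aryl group and gives (2R,3R)-2-[3,4-bis(benzyloxy)phenyl]-5,7-bis[(4-methylbenzyl)oxy]-3,4-dihydro-2H-chromen-3-ol F4. DCC/DMAP esterification of F4 with acid 18 comes back to the route at 21.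

Step 7 (anti-selective aryl addition to the α-chloro lactol). Enolisation or epimerisation of the α-chloro aldehyde, or a low anti:syn ratio, would erode both stereocentres. Fallback, setting out from 7: K2CO3, MeCN, rt lets the phenoxide of the open form displace chloride with inversion to give (2S)-4,6-bis[(4-methylbenzyl)oxy]-2,3-dihydro-1-benzofuran-2-carbaldehyde F5. Addition of 11 to F5 pre-complexed with MgBr2·OEt2 (CH2Cl2/THF, −78 °C) is then chelation-controlled between ring oxygen and carbonyl and gives the threo carbinol, so the fallback comes back at 13 and passes over 12.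

Step 8 (phenoxide displacement versus epoxide formation). If the secondary alkoxide closes to the trans-epoxide first, the phenoxide opens it to the erythro carbinol, which leads to the 2,3-trans series. Fallback, setting out from 12: TBSOTf (2.2 equiv), 2,6-lutidine gives the O,O'-bis(tert-butyldimethylsilyl) ether of chlorohydrin 12 F6. K2CO3 in MeOH/THF cleaves only the aryl silyl ether, and the phenoxide closes on C–Cl while the secondary oxygen is blocked, giving the tert-butyldimethylsilyl ether of carbinol 13 F7. Bu4NF in THF then frees the alcohol and comes back at 13.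

**Further compounds**
F1 | step 14 | 2-{[(2S,3S)-3-[3,4-bis(benzyloxy)phenyl]oxiran-2-yl]methyl}-3,5-bis[(4-methylbenzyl)oxy]phenol | [C@@H]1(c2ccc(OCc3ccccc3)c(OCc3ccccc3)c2)O[C@H]1Cc1c(O)cc(OCc2ccc(C)cc2)cc1OCc1ccc(C)cc1
F2 | step 14 | (2R,3S)-2-[3,4-bis(benzyloxy)phenyl]-5,7-bis[(4-methylbenzyl)oxy]-3,4-dihydro-2H-chromen-3-ol | O[C@H]1Cc2c(OCc3ccc(C)cc3)cc(OCc3ccc(C)cc3)cc2O[C@@H]1c1ccc(OCc2ccccc2)c(OCc2ccccc2)c1
F3 | step 14 | (2R)-2-[3,4-bis(benzyloxy)phenyl]-5,7-bis[(4-methylbenzyl)oxy]-2H-chromen-3(4H)-one | O=C1Cc2c(OCc3ccc(C)cc3)cc(OCc3ccc(C)cc3)cc2O[C@@H]1c1ccc(OCc2ccccc2)c(OCc2ccccc2)c1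
F4 | step 14 | (2R,3R)-2-[3,4-bis(benzyloxy)phenyl]-5,7-bis[(4-methylbenzyl)oxy]-3,4-dihydro-2H-chromen-3-ol | O[C@@H]1Cc2c(OCc3ccc(C)cc3)cc(OCc3ccc(C)cc3)cc2O[C@@H]1c1ccc(OCc2ccccc2)c(OCc2ccccc2)c1
F5 | step 7 | (2S)-4,6-bis[(4-methylbenzyl)oxy]-2,3-dihydro-1-benzofuran-2-carbaldehyde | O=C[C@@H]1Cc2c(OCc3ccc(C)cc3)cc(OCc3ccc(C)cc3)cc2O1
F6 | step 8 | O,O'-bis(tert-butyldimethylsilyl) ether of chlorohydrin 12 (1S,2R) | CC(C)(C)[Si](C)(C)O[C@@H](c1ccc(OCc2ccccc2)c(OCc2ccccc2)c1)[C@H](Cl)Cc1c(O[Si](C)(C)C(C)(C)C)cc(OCc2ccc(C)cc2)cc1OCc1ccc(C)cc1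
F7 | step 8 | tert-butyldimethylsilyl ether of carbinol 13 (αS,2S) | CC(C)(C)[Si](C)(C)O[C@@H](c1ccc(OCc2ccccc2)c(OCc2ccccc2)c1)[C@@H]1Cc2c(OCc3ccc(C)cc3)cc(OCc3ccc(C)cc3)cc2O1
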